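**Plan**

- Locants are those of the tetralin core of the target: C1 = ArCH, C2 and C3 = the two CH(CH2OH) carbons, C4 = benzylic CH2, C4a/C8a = ring-fusion carbons, OH on C7, OMe on C6.
- Retrosynthetic cuts, in order: both CH2OH back to CO2Me; C4–C4a (the carbocycle opens to an acyclic 2-(diarylmethyl)-3-methylenesuccinate); C3–C4 (Mannich methylenation); C2–C3 (enolate alkylation); C1–C8a (asymmetric aryl transfer to a ferulate).
- Forward: the chain is joined first (ferulate + arylboronate → 3,3-diarylpropanoate → succinate → itaconate). The cyclohexane ring of the tetralin is closed last onto the finished arene, and ester reduction ends the route.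
- Enabling feature: the C7 hydroxyl is para to C4a, and C4 is the β-carbon of the C3 ester. A phenoxide at O7 makes C4a a carbon nucleophile that can reach an acrylate terminus in a 6-endo closure.
- Stereochemistry: C1 comes from the chiral diene–rhodium catalyst (step 3). C2 and C3 come from base equilibration of the diester to the all-equatorial trans,trans isomer under control of C1 (step 6).

Key step: step 6

Assumption: the (1R,4R)-diene ligand is taken to expose the enantioface of 2 that gives the (R)-diarylmethine; should the sense prove opposite, the enantiomeric ligand is used and nothing else changes.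

**Route**

Step 1
Reactants: 1 methyl (2E)-3-(4-hydroxy-3-methoxyphenyl)prop-2-enoate (methyl ferulate)
Product: 2 methyl (2E)-3-[3-methoxy-4-(triisopropylsilyloxy)phenyl]prop-2-enoate
Conditions: iPr3SiCl (1.2 equiv), imidazole (2.5 equiv), DMF, rt
Reagents that add atoms: triisopropylsilyl chloride, CC(C)[Si](Cl)(C(C)C)C(C)C
Why: Imidazole-promoted O-silylation of the phenol masks the acidic OH for the enolate steps and installs the fluoride-labile group that is removed in step 6; no stereocentre is formed.

Step 2
Reactants: 3 2-methoxy-5-(4,4,5,5-tetramethyl-1,3,2-dioxaborolan-2-yl)phenol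
Product: 4 triisopropyl[2-methoxy-5-(4,4,5,5-tetramethyl-1,3,2-dioxaborolan-2-yl)phenoxy]silane
Conditions: iPr3SiCl (1.2 equiv), imidazole (2.5 equiv), DMF, rt
Reagents that add atoms: triisopropylsilyl chloride, CC(C)[Si](Cl)(C(C)C)C(C)C
Why: The same phenol silylation protects the oxygen that later becomes the phenoxide trigger (O7), and the pinacol boronate is inert to these conditions.

Step 3
Reactants: 2 methyl (2E)-3-[3-methoxy-4-(triisopropylsilyloxy)phenyl]prop-2-enoate; 4 triisopropyl[2-methoxy-5-(4,4,5,5-tetramethyl-1,3,2-dioxaborolan-2-yl)phenoxy]silane (2 equiv)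
Product: 5 methyl (3R)-3-[4-methoxy-3-(triisopropylsilyloxy)phenyl]-3-[3-methoxy-4-(triisopropylsilyloxy)phenyl]propanoate
Conditions: [RhCl(C2H4)2]2 (2.5 mol%), (1R,4R)-2,5-diphenylbicyclo[2.2.2]octa-2,5-diene (5.5 mol%), KOH (20 mol%), 1,4-dioxane/H2O 10:1, 50 °C
Reagents that add atoms: none
Why: In this Hayashi–Miyaura asymmetric 1,4-addition the aryl–rhodium species formed by transmetalation from boron inserts the enoate on the enantioface left open by the chiral diene and the rhodium enolate is hydrolysed, so the diarylmethine C1 is set by the ligand even though the two aryl groups are nearly alike, because they enter from different reagents.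

Step 4
Reactants: 5 methyl (3R)-3-[4-methoxy-3-(triisopropylsilyloxy)phenyl]-3-[3-methoxy-4-(triisopropylsilyloxy)phenyl]propanoate
Product: 6 dimethyl 2-{(R)-[4-methoxy-3-(triisopropylsilyloxy)phenyl][3-methoxy-4-(triisopropylsilyloxy)phenyl]methyl}butanedioate (both C2 epimers)
Conditions: LiN(iPr)2 (1.1 equiv), THF, −78 °C; BrCH2CO2Me (1.3 equiv), DMPU, −78 → −20 °C
Reagents that add atoms: methyl bromoacetate, COC(=O)CBr
Why: Alkylation of the kinetic lithium ester enolate (SN2 on the α-bromo ester) forms the C2–C3 bond; the C2 configuration is left uncontrolled on purpose because it is re-set thermodynamically in step 6, and the non-acidic C1 is untouched.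

Step 5
Reactants: 6 dimethyl 2-{(R)-[4-methoxy-3-(triisopropylsilyloxy)phenyl][3-methoxy-4-(triisopropylsilyloxy)phenyl]methyl}butanedioate
Product: 9 dimethyl 2-{(R)-[4-methoxy-3-(triisopropylsilyloxy)phenyl][3-methoxy-4-(triisopropylsilyloxy)phenyl]methyl}-3-methylidenebutanedioate (both C2 epimers), via Mannich base 7 (not isolated), via methiodide 8 (not isolated)
Conditions: LiN(iPr)2 (1.15 equiv), THF, −78 °C; Me2N=CH2+ I− (2 equiv), −78 °C → rt; then MeI (10 equiv), MeOH, rt; then aq. NaHCO3/CH2Cl2, rt
Reagents that add atoms: N,N-dimethylmethyleneiminium iodide (Eschenmoser's salt), C=[N+](C)C.[I-]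
Why: Kinetic deprotonation should occur at the unhindered C3 methylene (C2–H is tertiary and shielded by the diarylmethyl group), and the Mannich reaction, N-methylation and E1cB loss of trimethylamine (Eschenmoser methylenation) then install the exocyclic CH2 that becomes C4.

Step 6
Reactants: 9 dimethyl 2-{(R)-[4-methoxy-3-(triisopropylsilyloxy)phenyl][3-methoxy-4-(triisopropylsilyloxy)phenyl]methyl}-3-methylidenebutanedioate
Product: 12 dimethyl (1R,2S,3S)-7-hydroxy-1-(4-hydroxy-3-methoxyphenyl)-6-methoxy-1,2,3,4-tetrahydronaphthalene-2,3-dicarboxylate, via bis-phenoxide 10 (not isolated), via epimer mixture 11 (not isolated)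
Conditions: Bu4NF (1 M in THF, 2.3 equiv), DMSO (0.01 M), Ar, 25 → 50 °C; then NaOMe (6 equiv), MeOH, 50 °C; then 1 M HCl to pH 5, 0 °C
Reagents that add atoms: none
Why: Proposed new method: fluoride removes both silyl groups to give two tetrabutylammonium phenoxides (10), and the carbon para to the oxygen of the 3-oxido-4-methoxyphenyl ring (the future C4a) adds to the CH2 terminus (C4) of the α-methylene ester, after which proton transfer within the cyclohexadienone/ester enolate pair gives the re-aromatised tetralin 11. The closest known reaction types are the phenoxide-driven para-C-alkylation of meta-tethered phenols (Ar2-6 participation) and the phosphate-buffered Pictet–Spengler closure of 3-hydroxyphenethylamines, here with the iminium replaced by an acrylate; addition of a phenoxide carbon to a simple α-alkylacrylate is not established, but the attack is intramolecular, the oxygen cannot reach C4, and re-aromatisation makes the C–C bond formation irreversible. The carbocycle (C1–C2–C3–C4–C4a–C8a) closes in the 6-endo-trig mode. C1 is untouched, and the new C3 centre and the epimeric C2 centre are both α to ester carbonyls and should be equilibrated by NaOMe to the isomer with the C1 aryl and both esters equatorial, so that C1 alone dictates the (2S,3S) configuration. The step needs ring and site selectivity: the other ring is a 4-oxidophenyl whose para carbon is the quaternary ipso carbon (attack there would be a 5-endo spirocyclisation) and whose ortho carbon cannot reach C4, while closure through the ortho carbon of the reacting ring, flanked by the benzhydryl carbon and the oxygen, is sterically disfavoured with the non-chelating ammonium counter-ion.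

Step 7
Reactants: 12 dimethyl (1R,2S,3S)-7-hydroxy-1-(4-hydroxy-3-methoxyphenyl)-6-methoxy-1,2,3,4-tetrahydronaphthalene-2,3-dicarboxylate
Product: 13 (6S,7S,8R)-8-(4-hydroxy-3-methoxyphenyl)-6,7-bis(hydroxymethyl)-3-methoxy-5,6,7,8-tetrahydronaphthalen-2-ol (the target)
Conditions: LiAlH4 (6 equiv), THF, 0 °C → 60 °C; then 1 M HCl, 0 °C
Reagents that add atoms: none
Why: LiAlH4 reduction of both esters gives the two primary alcohols, the phenols being only deprotonated and returned on acidic work-up, and the configuration of 12 should be carried over because reduction of the thermodynamic diester is faster than any enolisation.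

**Compound list**

1 | methyl (2E)-3-(4-hydroxy-3-methoxyphenyl)prop-2-enoate (methyl ferulate) | COC(=O)/C=C/c1ccc(O)c(OC)c1 | starting material
2 | methyl (2E)-3-[3-methoxy-4-(triisopropylsilyloxy)phenyl]prop-2-enoate | COC(=O)/C=C/c1ccc(O[Si](C(C)C)(C(C)C)C(C)C)c(OC)c1 | intermediate
3 | 2-methoxy-5-(4,4,5,5-tetramethyl-1,3,2-dioxaborolan-2-yl)phenol | COc1ccc(cc1O)B1OC(C)(C)C(C)(C)O1 | starting material
4 | triisopropyl[2-methoxy-5-(4,4,5,5-tetramethyl-1,3,2-dioxaborolan-2-yl)phenoxy]silane | COc1ccc(cc1O[Si](C(C)C)(C(C)C)C(C)C)B1OC(C)(C)C(C)(C)O1 | intermediate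
5 | methyl (3R)-3-[4-methoxy-3-(triisopropylsilyloxy)phenyl]-3-[3-methoxy-4-(triisopropylsilyloxy)phenyl]propanoate | COc1cc([C@@H](CC(=O)OC)c2ccc(OC)c(O[Si](C(C)C)(C(C)C)C(C)C)c2)ccc1O[Si](C(C)C)(C(C)C)C(C)C | intermediate
6 | dimethyl 2-{(R)-[4-methoxy-3-(triisopropylsilyloxy)phenyl][3-methoxy-4-(triisopropylsilyloxy)phenyl]methyl}butanedioate, both C2 epimers | COc1cc([C@@H](C(CC(=O)OC)C(=O)OC)c2ccc(OC)c(O[Si](C(C)C)(C(C)C)C(C)C)c2)ccc1O[Si](C(C)C)(C(C)C)C(C)C | intermediate
7 | dimethyl 2-{(R)-[4-methoxy-3-(triisopropylsilyloxy)phenyl][3-methoxy-4-(triisopropylsilyloxy)phenyl]methyl}-3-[(dimethylamino)methyl]butanedioate (Mannich base, diastereomer mixture) | COc1cc([C@@H](C(C(CN(C)C)C(=O)OC)C(=O)OC)c2ccc(OC)c(O[Si](C(C)C)(C(C)C)C(C)C)c2)ccc1O[Si](C(C)C)(C(C)C)C(C)C | intermediate (not isolated)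
8 | trimethylammonium iodide formed by N-methylation of 7 (methiodide) | COc1cc([C@@H](C(C(C[N+](C)(C)C)C(=O)OC)C(=O)OC)c2ccc(OC)c(O[Si](C(C)C)(C(C)C)C(C)C)c2)ccc1O[Si](C(C)C)(C(C)C)C(C)C.[I-] | intermediate (not isolated)
9 | dimethyl 2-{(R)-[4-methoxy-3-(triisopropylsilyloxy)phenyl][3-methoxy-4-(triisopropylsilyloxy)phenyl]methyl}-3-methylidenebutanedioate, both C2 epimers | COc1cc([C@@H](C(C(=C)C(=O)OC)C(=O)OC)c2ccc(OC)c(O[Si](C(C)C)(C(C)C)C(C)C)c2)ccc1O[Si](C(C)C)(C(C)C)C(C)C | intermediate
10 | bis(tetrabutylammonium) bis-phenoxide of dimethyl 2-[(S)-(3-hydroxy-4-methoxyphenyl)(4-hydroxy-3-methoxyphenyl)methyl]-3-methylidenebutanedioate (same spatial arrangement at the benzhydryl carbon as in 9; only the descriptor changes with the substituent priorities) | COc1cc([C@@H](C(C(=C)C(=O)OC)C(=O)OC)c2ccc(OC)c([O-])c2)ccc1[O-].CCCC[N+](CCCC)(CCCC)CCCC.CCCC[N+](CCCC)(CCCC)CCCC | intermediate (not isolated)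
11 | dimethyl (1R)-7-hydroxy-1-(4-hydroxy-3-methoxyphenyl)-6-methoxy-1,2,3,4-tetrahydronaphthalene-2,3-dicarboxylate, mixture of C2/C3 epimers (drawn protonated; present in the flask as its phenoxide) | COc1cc([C@@H]2c3cc(O)c(OC)cc3CC(C(=O)OC)C2C(=O)OC)ccc1O | intermediate (not isolated)
12 | dimethyl (1R,2S,3S)-7-hydroxy-1-(4-hydroxy-3-methoxyphenyl)-6-methoxy-1,2,3,4-tetrahydronaphthalene-2,3-dicarboxylate | COc1cc([C@@H]2c3cc(O)c(OC)cc3C[C@H](C(=O)OC)[C@H]2C(=O)OC)ccc1O | intermediate
13 | (6S,7S,8R)-8-(4-hydroxy-3-methoxyphenyl)-6,7-bis(hydroxymethyl)-3-methoxy-5,6,7,8-tetrahydronaphthalen-2-ol (1,2-trans-2,3-trans; (1R,2S,3S) in the locants used above) | COc1cc([C@@H]2c3cc(O)c(OC)cc3C[C@H](CO)[C@H]2CO)ccc1O | target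

**Totals**

Total step count: 7. Longest linear sequence: 6 steps (steps 1, 3, 4, 5, 6, 7); step 2 is a one-step side branch.

**Steps most likely to fail**

Step 6 (carries the label). The phenoxide carbon may add too slowly to the weakly electrophilic α-alkylacrylate. Base-induced migration of the exocyclic double bond into the succinate backbone, or closure through the ortho carbon, could then compete. The fallback uses known chemistry with the polarity of activation reversed. It sets out from 9: buffered desilylation (Bu4NF/AcOH 1:1, THF, 0 °C) gives the neutral bis-phenol dimethyl 2-[(S)-(3-hydroxy-4-methoxyphenyl)(4-hydroxy-3-methoxyphenyl)methyl]-3-methylidenebutanedioate F1 without forming a phenoxide. Brønsted-acid Friedel–Crafts conjugate hydroarylation (CF3SO3H, (CF3)2CHOH, 0 °C → rt) then closes the same C4–C4a bond in the 6-endo mode. The ring attacked para to its free hydroxyl should be favoured over the ring that could only react para to a methoxy group, though this discrimination is weaker than in the phenoxide mode. The product is 11, where the fallback comes back to the route, and NaOMe/MeOH as in step 6 takes it to 12.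

Step 3. Turnover may be low with the electron-rich, deactivated enoate, protodeboronation of the electron-rich boronate may compete, and enantioface discrimination may be insufficient. The fallback sets C1 by hydride delivery instead of aryl delivery. It sets out from 2 and 4: an oxidative boron-Heck coupling (Pd(OAc)2, 2,9-dimethyl-1,10-phenanthroline, O2, DMF, 50 °C) should give methyl (2E)-3-[4-methoxy-3-(triisopropylsilyloxy)phenyl]-3-[3-methoxy-4-(triisopropylsilyloxy)phenyl]prop-2-enoate F2, with the incoming aryl trans to the ester through syn-insertion and syn-β-hydride elimination. Copper hydride-catalysed asymmetric 1,4-reduction (Cu(OAc)2, a chiral bisphosphine such as (S)-DTBM-SEGPHOS, polymethylhydrosiloxane, t-BuOH, toluene, rt) then adds hydride to one face of the geometrically defined alkene and comes back to the route at 5. The ligand enantiomer is chosen to match the alkene geometry.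

Step 5. Regiocontrol in the kinetic deprotonation (C3 against C2) may be lost, and the new double bond may migrate into conjugation with both esters during the ammonium elimination. The fallback places the one-carbon unit under thermodynamic control. It sets out from 6: Claisen formylation (NaH, HCO2Me, THF, rt) gives dimethyl 2-[(R)-diarylmethyl]-3-formylbutanedioate F3 (aryl groups as in 6), because only the C3-formyl product can rest as a stabilised enolate. NaBH4 (MeOH, −20 °C) reduces the formyl group to dimethyl 2-[(R)-diarylmethyl]-3-(hydroxymethyl)butanedioate F4. Mesylation (MsCl, Et3N, CH2Cl2, 0 °C) gives dimethyl 2-[(R)-diarylmethyl]-3-[(methylsulfonyloxy)methyl]butanedioate F5, which eliminates with the excess Et3N at rt and comes back to the route at 9.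

Further compounds
F1 | step 6 | dimethyl 2-[(S)-(3-hydroxy-4-methoxyphenyl)(4-hydroxy-3-methoxyphenyl)methyl]-3-methylidenebutanedioate, both C2 epimers | COc1cc([C@@H](C(C(=C)C(=O)OC)C(=O)OC)c2ccc(OC)c(O)c2)ccc1O
F2 | step 3 | methyl (2E)-3-[4-methoxy-3-(triisopropylsilyloxy)phenyl]-3-[3-methoxy-4-(triisopropylsilyloxy)phenyl]prop-2-enoate | COC(=O)/C=C(/c1ccc(OC)c(O[Si](C(C)C)(C(C)C)C(C)C)c1)c1ccc(O[Si](C(C)C)(C(C)C)C(C)C)c(OC)c1
F3 | step 5 | dimethyl 2-{(R)-[4-methoxy-3-(triisopropylsilyloxy)phenyl][3-methoxy-4-(triisopropylsilyloxy)phenyl]methyl}-3-formylbutanedioate, diastereomer mixture, drawn as the aldehyde tautomer | COc1cc([C@@H](C(C(C=O)C(=O)OC)C(=O)OC)c2ccc(OC)c(O[Si](C(C)C)(C(C)C)C(C)C)c2)ccc1O[Si](C(C)C)(C(C)C)C(C)C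
F4 | step 5 | dimethyl 2-{(R)-[4-methoxy-3-(triisopropylsilyloxy)phenyl][3-methoxy-4-(triisopropylsilyloxy)phenyl]methyl}-3-(hydroxymethyl)butanedioate, diastereomer mixture | COc1cc([C@@H](C(C(CO)C(=O)OC)C(=O)OC)c2ccc(OC)c(O[Si](C(C)C)(C(C)C)C(C)C)c2)ccc1O[Si](C(C)C)(C(C)C)C(C)C
F5 | step 5 | dimethyl 2-{(R)-[4-methoxy-3-(triisopropylsilyloxy)phenyl][3-methoxy-4-(triisopropylsilyloxy)phenyl]methyl}-3-[(methylsulfonyloxy)methyl]butanedioate, diastereomer mixture | COc1cc([C@@H](C(C(COS(C)(=O)=O)C(=O)OC)C(=O)OC)c2ccc(OC)c(O[Si](C(C)C)(C(C)C)C(C)C)c2)ccc1O[Si](C(C)C)(C(C)C)C(C)C
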